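**Retrosynthetic overview**
1. Target 26 ⇐ PMB ether 25 (DDQ) ⇐ keto-aldehyde 23 + 3-methylbut-2-enoyl chloride 24 (E-selective enol O-acylation) ⇐ diol 22 (double oxidation).
2. 22 ⇐ 2-methylene-3-acetoxycycloheptanone 20 (SN2′ transposition with 4-methoxybenzyl alcohol) ⇐ acyclic 2-methylene enal 19 by 7-endo-trig acyl-radical cyclisation onto a 1,1-disubstituted alkene (C1–C7 bond; C6 set by H-atom transfer).
3. 19 ⇐ lactol 14 + lithiated 2-bromoacrolein dimethyl acetal 15 (brings C1, C2 and the future CH2OH carbon).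
4. 14 ⇐ δ-lactone 13 ⇐ 5,6-dihydro-2H-pyran-2-one 4 by Rh-catalysed asymmetric conjugate alkenylation (C5), then enolate alkylation with homoprenyl iodide 9 and with MeI (quaternary C4).
5. Rings: the δ-lactone ring comes with 4 and is opened in step 6; the cycloheptenone, the only carbocycle, is formed in step 8.

Assumption: ring positions are numbered as in cyclohept-2-en-1-one (C1 carbonyl, C2 bearing CH2OH, C4 quaternary, C5 and C6 the CH stereocentres); the side-chain carbinol CH(O)CH3 made in step 1 and the C3 carbinol made in step 6 are carried as epimer mixtures and left undefined in the SMILES, because both become sp2 carbons later.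

**Step 1**
Reactants: 1 2,3-dibromoprop-1-ene; 2 acetaldehyde
Product: 3 4-bromopent-4-en-2-ol (racemic)
Conditions: In powder, THF/H2O (1:1), rt
Reagents that add atoms: none
Why: Barbier-type indium-mediated 2-bromoallylation of an aldehyde in water, in which only the allylic C–Br bond takes up the metal while the vinylic bromide survives; the carbinol centre is racemic and is oxidised away in step 10.

**Step 2**
Reactants: 3 4-bromopent-4-en-2-ol; 4 5,6-dihydro-2H-pyran-2-one
Product: 8 (4R)-4-(4-hydroxypent-1-en-2-yl)oxan-2-one, via dilithio alkoxide 5 (not isolated), via lithium alkenyltrimethoxyborate 6 (not isolated), via alkenylboronic acid 7 (not isolated)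
Conditions: t-BuLi (3.1 equiv), Et2O, −78 °C; B(OMe)3, −78 °C → rt; 1 M HCl wash; then 4, [Rh(OH)((R)-BINAP)]2 (3 mol % Rh), 1,4-dioxane/H2O (10:1), 40 °C
Reagents that add atoms: none
Why: Hayashi–Miyaura rhodium-catalysed asymmetric conjugate addition, in which the alkenyl–Rh/(R)-BINAP species adds to one enantioface of the lactone and the oxa-π-allyl rhodium is protonated by water, setting the future C5 (ligand sense chosen by analogy with aryl additions to this lactone), while the neutral boronic-acid conditions keep the lactone intact.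

**Step 3**
Reactants: 8 (4R)-4-(4-hydroxypent-1-en-2-yl)oxan-2-one; 9 5-iodo-2-methylpent-2-ene
Product: 11 (3S,4R)-4-(4-hydroxypent-1-en-2-yl)-3-(4-methylpent-3-en-1-yl)oxan-2-one, via dilithium enolate alkoxide 10 (not isolated)
Conditions: LiN(i-Pr)2 (2.2 equiv), THF, −78 °C; then 9, DMPU, −78 → −20 °C
Reagents that add atoms: none
Why: Lactone enolate alkylation with a primary iodide (the second equivalent of base holds the side-chain hydroxyl as its alkoxide); the new α-centre forms trans but is planarised again in step 4, so only regiochemistry matters here.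

**Step 4**
Reactants: 11 (3S,4R)-4-(4-hydroxypent-1-en-2-yl)-3-(4-methylpent-3-en-1-yl)oxan-2-one
Product: 13 (3R,4S)-4-(4-hydroxypent-1-en-2-yl)-3-methyl-3-(4-methylpent-3-en-1-yl)oxan-2-one, via dilithium enolate alkoxide 12 (not isolated)
Conditions: LiN(i-Pr)2 (2.2 equiv), THF/DMPU, −78 °C; then MeI (1.1 equiv), −78 °C
Reagents that add atoms: iodomethane, CI
Why: Diastereoselective alkylation of the trisubstituted lactone enolate, in which the small electrophile MeI enters anti to the adjacent alkenyl substituent, so the quaternary carbon (target C4, R) carries methyl trans and the homoprenyl chain cis to the alkenyl group.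

**Step 5**
Reactants: 13 (3R,4S)-4-(4-hydroxypent-1-en-2-yl)-3-methyl-3-(4-methylpent-3-en-1-yl)oxan-2-one
Product: 14 (3R,4S)-4-(4-hydroxypent-1-en-2-yl)-3-methyl-3-(4-methylpent-3-en-1-yl)oxan-2-ol (lactol, anomer mixture)
Conditions: i-Bu2AlH (2.2 equiv), CH2Cl2, −78 °C; aq. potassium sodium tartrate
Reagents that add atoms: none
Why: Partial lactone reduction, in which the tetrahedral aluminium hemiacetal is stable at −78 °C and gives the lactol (a masked neopentyl aldehyde) on work-up; no stereocentre is touched.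

**Step 6**
Reactants: 14 lactol; 15 2-bromo-3,3-dimethoxyprop-1-ene
Product: 18 (4R,5S)-5-(4-acetoxypent-1-en-2-yl)-1,1-dimethoxy-4-methyl-2-methylidene-4-(4-methylpent-3-en-1-yl)heptane-3,7-diyl diacetate, via alkenyllithium acetal 16 (not isolated), via trilithium trialkoxide 17 (not isolated)
Conditions: 15 (4.5 equiv), t-BuLi (9 equiv), THF, −78 °C; then 14, −78 → −30 °C; then Ac2O (8 equiv), −30 °C → rt
Reagents that add atoms: acetic anhydride, CC(=O)OC(C)=O
Why: Bromine–lithium exchange gives an acrolein α-anion equivalent that undergoes 1,2-addition to the open hydroxy-aldehyde form of the lactol, and in situ acetylation of the three lithium alkoxides installs the allylic acetate leaving group and protects the other two hydroxyls; the new C3 carbinol is an epimer mixture that converges in step 9.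

**Step 7**
Reactants: 18 triacetate dimethyl acetal
Product: 19 (4R,5S)-3,7-diacetoxy-5-(4-acetoxypent-1-en-2-yl)-4-methyl-2-methylidene-4-(4-methylpent-3-en-1-yl)heptanal
Conditions: PPTS (0.2 equiv), acetone/H2O (10:1), rt
Reagents that add atoms: water, O
Why: Acid-catalysed acetal hydrolysis of a labile allylic acetal unmasks the 2-methylene aldehyde while the acetates and the alkenes survive; no stereocentre is touched.

**Step 8**
Reactants: 19 triacetate enal
Product: 20 (4R,5S,6S)-3-acetoxy-5-(2-acetoxyethyl)-6-(2-acetoxypropyl)-4-methyl-2-methylidene-4-(4-methylpent-3-en-1-yl)cycloheptan-1-one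
Conditions: tert-dodecanethiol (0.5 equiv), AIBN (0.3 equiv, syringe pump), PhCl (0.01 M), 80 °C
Reagents that add atoms: none
Why: Proposed new method: a thiyl radical abstracts the formyl hydrogen of the 2-methylene enal, the resulting sigma acyl radical (which cannot decarbonylate and is merely returned to 19 if reduced early) closes 7-endo-trig on the unsubstituted CH2 of the 1,1-disubstituted alkene (6-exo would attack the fully substituted carbon, and the hindered, electron-rich trisubstituted side-chain alkene is a poor partner for a nucleophilic acyl radical), forming C1–C7 and the only carbocycle, and the tertiary C6 radical then takes hydrogen from the bulky thiol on the face opposite the C5 side chain, which places the C6 substituent cis to it (6S); the closest known chemistry is thiol-catalysed radical hydroacylation of alkenals (polarity-reversal catalysis) and 7-endo acyl-radical cyclisation of selenoesters.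

**Step 9**
Reactants: 20 2-methylene-3-acetoxycycloheptanone
Product: 22 (4R,5S,6S)-5-(2-hydroxyethyl)-6-(2-hydroxypropyl)-2-[(4-methoxybenzyloxy)methyl]-4-methyl-4-(4-methylpent-3-en-1-yl)cyclohept-2-en-1-one, via PMB ether diacetate 21 (not isolated)
Conditions: 4-MeOC6H4CH2OH (5 equiv), Cs2CO3 (1.5 equiv), THF, 0 °C; then MeOH, 0 °C → rt
Reagents that add atoms: 4-methoxybenzyl alcohol, COc1ccc(CO)cc1
Why: SN2′ substitution of a Morita–Baylis–Hillman-type acetate (alkoxide conjugate addition to the exo-methylene ketone, then E1cB loss of the C3 acetate) gives the endocyclic 2-(alkoxymethyl) enone whose geometry is fixed by the ring, and base methanolysis then frees the two remaining alcohols; both C3 epimers converge and C4 to C6 are untouched.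

**Step 10**
Reactants: 22 diol
Product: 23 (4R,5S,6S)-2-[(4-methoxybenzyloxy)methyl]-4-methyl-4-(4-methylpent-3-en-1-yl)-5-(2-oxoethyl)-6-(2-oxopropyl)cyclohept-2-en-1-one
Conditions: Dess–Martin periodinane (3 equiv), CH2Cl2, 0 °C → rt
Reagents that add atoms: none
Why: Dess–Martin oxidation converts the primary alcohol to the aldehyde and the secondary alcohol to the methyl ketone in one operation under neutral conditions; C5 and C6 are β to the new carbonyls and cannot epimerise.

**Step 11**
Reactants: 23 keto-aldehyde; 24 3-methylbut-2-enoyl chloride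
Product: 25 (4R,5R,6S)-2-[(4-methoxybenzyloxy)methyl]-4-methyl-4-(4-methylpent-3-en-1-yl)-5-[(E)-2-(3-methylbut-2-enoyloxy)ethenyl]-6-(2-oxopropyl)cyclohept-2-en-1-one
Conditions: 24 (3 equiv), Et3N (5 equiv), DMAP (0.2 equiv), CH2Cl2, −20 °C → rt
Reagents that add atoms: none
Why: Enol ester formation by O-acylation, in which the amine enolises the aldehyde (far more readily than either ketone) and the acylpyridinium captures the enol; the E geometry is preferred because the Z enol suffers A1,3 strain with the branched C5 substituent.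

**Step 12**
Reactants: 25 PMB-protected enol ester
Product: 26 (4R,5R,6S)-2-(hydroxymethyl)-4-methyl-4-(4-methylpent-3-en-1-yl)-5-[(E)-2-(3-methylbut-2-enoyloxy)ethenyl]-6-(2-oxopropyl)cyclohept-2-en-1-one (CNP0415257.2)
Conditions: DDQ (1.5 equiv), CH2Cl2/pH 7 buffer (10:1), 0 °C
Reagents that add atoms: none
Why: Oxidative PMB ether cleavage (benzylic hydride abstraction by DDQ, then hydrolysis of the oxocarbenium ion) under buffered conditions that spare the enol ester, the enone and the trisubstituted alkene.

**Compound list**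
1 | 2,3-dibromoprop-1-ene | C=C(Br)CBr | starting material
2 | acetaldehyde | CC=O | starting material
3 | 4-bromopent-4-en-2-ol (racemic) | CC(O)CC(Br)=C | intermediate
4 | 5,6-dihydro-2H-pyran-2-one | O=C1C=CCCO1 | starting material
5 | lithium 4-lithiopent-4-en-2-olate | [Li]OC(C)CC([Li])=C | intermediate (not isolated)
6 | lithium trimethoxy(4-lithiooxypent-1-en-2-yl)borate | [Li+].[Li]OC(C)CC(=C)[B-](OC)(OC)OC | intermediate (not isolated)
7 | (4-hydroxypent-1-en-2-yl)boronic acid | CC(O)CC(=C)B(O)O | intermediate (not isolated)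
8 | (4R)-4-(4-hydroxypent-1-en-2-yl)oxan-2-one (epimers at the side-chain carbinol) | O=C1OCC[C@@H](C(=C)CC(C)O)C1 | intermediate
9 | 5-iodo-2-methylpent-2-ene | CC(C)=CCCI | starting material
10 | dilithium enolate alkoxide of 8 | [Li]OC1=C[C@H](C(=C)CC(C)O[Li])CCO1 | intermediate (not isolated)
11 | (3S,4R)-4-(4-hydroxypent-1-en-2-yl)-3-(4-methylpent-3-en-1-yl)oxan-2-one | O=C1OCC[C@@H](C(=C)CC(C)O)[C@@H]1CCC=C(C)C | intermediate
12 | dilithium enolate alkoxide of 11 | [Li]OC1=C(CCC=C(C)C)[C@H](C(=C)CC(C)O[Li])CCO1 | intermediate (not isolated)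
13 | (3R,4S)-4-(4-hydroxypent-1-en-2-yl)-3-methyl-3-(4-methylpent-3-en-1-yl)oxan-2-one | O=C1OCC[C@@H](C(=C)CC(C)O)[C@@]1(C)CCC=C(C)C | intermediate
14 | (3R,4S)-4-(4-hydroxypent-1-en-2-yl)-3-methyl-3-(4-methylpent-3-en-1-yl)oxan-2-ol (anomers) | OC1OCC[C@@H](C(=C)CC(C)O)[C@@]1(C)CCC=C(C)C | intermediate
15 | 2-bromo-3,3-dimethoxyprop-1-ene (2-bromoacrolein dimethyl acetal) | COC(OC)C(Br)=C | starting material
16 | (3,3-dimethoxyprop-1-en-2-yl)lithium | COC(OC)C([Li])=C | intermediate (not isolated)
17 | trilithium trialkoxide of (4R,5S)-5-(4-hydroxypent-1-en-2-yl)-1,1-dimethoxy-4-methyl-2-methylidene-4-(4-methylpent-3-en-1-yl)heptane-3,7-diol | [Li]OCC[C@@H](C(=C)CC(C)O[Li])[C@@](C)(CCC=C(C)C)C(O[Li])C(=C)C(OC)OC | intermediate (not isolated)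
18 | (4R,5S)-5-(4-acetoxypent-1-en-2-yl)-1,1-dimethoxy-4-methyl-2-methylidene-4-(4-methylpent-3-en-1-yl)heptane-3,7-diyl diacetate | CC(=O)OCC[C@@H](C(=C)CC(C)OC(C)=O)[C@@](C)(CCC=C(C)C)C(OC(C)=O)C(=C)C(OC)OC | intermediate
19 | (4R,5S)-3,7-diacetoxy-5-(4-acetoxypent-1-en-2-yl)-4-methyl-2-methylidene-4-(4-methylpent-3-en-1-yl)heptanal | CC(=O)OCC[C@@H](C(=C)CC(C)OC(C)=O)[C@@](C)(CCC=C(C)C)C(OC(C)=O)C(=C)C=O | intermediate
20 | (4R,5S,6S)-3-acetoxy-5-(2-acetoxyethyl)-6-(2-acetoxypropyl)-4-methyl-2-methylidene-4-(4-methylpent-3-en-1-yl)cycloheptan-1-one | CC(=O)OCC[C@H]1[C@@H](CC(C)OC(C)=O)CC(=O)C(=C)C(OC(C)=O)[C@]1(C)CCC=C(C)C | intermediate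
21 | (4R,5S,6S)-5-(2-acetoxyethyl)-6-(2-acetoxypropyl)-2-[(4-methoxybenzyloxy)methyl]-4-methyl-4-(4-methylpent-3-en-1-yl)cyclohept-2-en-1-one | CC(=O)OCC[C@H]1[C@@H](CC(C)OC(C)=O)CC(=O)C(COCc2ccc(OC)cc2)=C[C@]1(C)CCC=C(C)C | intermediate (not isolated)
22 | (4R,5S,6S)-5-(2-hydroxyethyl)-6-(2-hydroxypropyl)-2-[(4-methoxybenzyloxy)methyl]-4-methyl-4-(4-methylpent-3-en-1-yl)cyclohept-2-en-1-one | OCC[C@H]1[C@@H](CC(C)O)CC(=O)C(COCc2ccc(OC)cc2)=C[C@]1(C)CCC=C(C)C | intermediate
23 | (4R,5S,6S)-2-[(4-methoxybenzyloxy)methyl]-4-methyl-4-(4-methylpent-3-en-1-yl)-5-(2-oxoethyl)-6-(2-oxopropyl)cyclohept-2-en-1-one | O=CC[C@H]1[C@@H](CC(C)=O)CC(=O)C(COCc2ccc(OC)cc2)=C[C@]1(C)CCC=C(C)C | intermediate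
24 | 3-methylbut-2-enoyl chloride | CC(C)=CC(Cl)=O | starting material
25 | (4R,5R,6S)-2-[(4-methoxybenzyloxy)methyl]-4-methyl-4-(4-methylpent-3-en-1-yl)-5-[(E)-2-(3-methylbut-2-enoyloxy)ethenyl]-6-(2-oxopropyl)cyclohept-2-en-1-one | CC(C)=CC(=O)O/C=C/[C@H]1[C@@H](CC(C)=O)CC(=O)C(COCc2ccc(OC)cc2)=C[C@]1(C)CCC=C(C)C | intermediate
26 | (4R,5R,6S)-2-(hydroxymethyl)-4-methyl-4-(4-methylpent-3-en-1-yl)-5-[(E)-2-(3-methylbut-2-enoyloxy)ethenyl]-6-(2-oxopropyl)cyclohept-2-en-1-one | CC(=O)C[C@H]1CC(=O)C(CO)=C[C@](C)(CCC=C(C)C)[C@H]1/C=C/OC(=O)C=C(C)C | target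

**Totals**
Total step count: 12. Longest linear sequence: 12 steps (1 → 26); 2, 4, 9, 15 and 24 enter as purchased materials.

**Three steps most likely to fail**

Step 8 (radical ring closure). The risks are a slow 7-endo closure, competing attack on the side-chain alkene, thiol addition to the alkenes, and a modest diastereomer ratio at C6. Fallback: from 19, Pinnick oxidation (NaClO2, NaH2PO4, 2-methylbut-2-ene) gives the 2-methylene carboxylic acid F1. 1-Chloro-N,N,2-trimethylprop-1-en-1-amine converts it under neutral conditions into the acid chloride F2, and PhSeSiMe3 then gives the Se-phenyl selenoester F3. Treatment of F3 with (Me3Si)3SiH and Et3B/air in benzene at 0 °C generates the same acyl radical by selenium abstraction in a thiol-free silane chain, at lower temperature and with a bulkier hydrogen donor, and the route is rejoined at 20.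

Step 9 (SN2′ etherification and deacetylation). The risks are acetate cleavage before conjugate addition, and bridged oxa-Michael addition of the freed primary alkoxide of 22 to C3 of the enone. Fallback: from 20, zerovalent palladium (Pd2(dba)3, dppe, THF, rt) ionises the allylic acetate to the 2-acyl π-allyl complex, which 4-methoxybenzyl alcohol captures at the CH2 terminus under neutral conditions to give 21. Acetate removal with K2CO3/MeOH at −10 °C, followed by immediate oxidation, rejoins the route at 22; this fallback makes no new compound (F0).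

Step 11 (enol ester formation). The risks are an E/Z mixture, intramolecular aldol reaction of the keto-aldehyde, and deconjugation of the acyl group through its vinylketene. Fallback: from 23, acylate at −40 °C with excess 24 so that the enol is trapped quickly whatever its geometry, and separate the (Z)-enol ester F4. F4 is then isomerised by reversible thiyl-radical addition–elimination (PhSH 10 mol %, AIBN, benzene, 80 °C), which equilibrates it to the less strained E isomer, and the route is rejoined at 25.

**Further compounds**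
F1 | step 8 | (4R,5S)-3,7-diacetoxy-5-(4-acetoxypent-1-en-2-yl)-4-methyl-2-methylidene-4-(4-methylpent-3-en-1-yl)heptanoic acid | CC(=O)OCC[C@@H](C(=C)CC(C)OC(C)=O)[C@@](C)(CCC=C(C)C)C(OC(C)=O)C(=C)C(O)=O
F2 | step 8 | (4R,5S)-3,7-diacetoxy-5-(4-acetoxypent-1-en-2-yl)-4-methyl-2-methylidene-4-(4-methylpent-3-en-1-yl)heptanoyl chloride | CC(=O)OCC[C@@H](C(=C)CC(C)OC(C)=O)[C@@](C)(CCC=C(C)C)C(OC(C)=O)C(=C)C(Cl)=O
F3 | step 8 | Se-phenyl (4R,5S)-3,7-diacetoxy-5-(4-acetoxypent-1-en-2-yl)-4-methyl-2-methylidene-4-(4-methylpent-3-en-1-yl)heptaneselenoate | CC(=O)OCC[C@@H](C(=C)CC(C)OC(C)=O)[C@@](C)(CCC=C(C)C)C(OC(C)=O)C(=C)C(=O)[Se]c1ccccc1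
F0 | step 9 | none | none
F4 | step 11 | (Z)-enol ester isomer of 25 | CC(C)=CC(=O)O/C=C\[C@H]1[C@@H](CC(C)=O)CC(=O)C(COCc2ccc(OC)cc2)=C[C@]1(C)CCC=C(C)C
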